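## Retrosynthetic overview

1. The target is a head-to-tail trimer of caffeyl alcohol (unit A = cinnamyl alcohol end, unit B = centre, unit C = free catechol end) with two trans-2-hydroxymethyl-3-aryl-1,4-benzodioxane rings: ring 1 (A/B) is 7R,8R and ring 2 (B/C) is 7S,8S, each with 8-O-4'/7-O-3' connectivity (C7 = benzylic carbon, C8 = carbon bearing C9).
2. Last disconnection: the three C9 alcohols (one allylic) come from three N-acyl camphorsultam imides, cleaved together in one hydride reduction.
3. Key disconnection: both dioxane rings come from one oxidative phenol-coupling cascade of caffeoyl sultams (O4 phenoxyl + C8 radical coupling, then p-quinone methide, then closure by the neighbouring 3-OH). The sultam on the C8-radical partner sets C8; trans closure sets C7.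
4. Ring order: ring 1 first, by homocoupling of the (2S)-sultam monomer (one molecule becomes unit A, the other unit B). Ring 2 second, in the same flask, by endwise cross-coupling of the dimer's free catechol with slowly added (2R)-sultam monomer (unit C).
5. Each monomer comes from 3,4-dihydroxybenzaldehyde and an N-bromoacetyl camphorsultam (one-pot Wittig), itself from the camphorsultam enantiomer and bromoacetyl bromide.

Assumption: the C8 radical of a caffeoyl sultam is attacked on its Cα-Re face with the (2R)-sultam (Cα-Si with the (2S)-sultam), as in other reactions of N-enoyl and α-radical N-acyl camphorsultams; if the coupling shows the opposite sense, 7 and 12 (with their precursors) exchange roles in step 5 and nothing else changes.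

## Route

Step 1
Reactants: 1 (1R)-(+)-2,10-camphorsultam; 2 bromoacetyl bromide
Product: 3 N-(bromoacetyl)-(2S)-bornane-10,2-sultam
Conditions: NaH (1.1 equiv), PhMe, 0 °C, 30 min; then 2 (1.2 equiv), 0 °C → rt
Reagents that add atoms: bromoacetyl bromide (2), BrCC(Br)=O
Why: N-acylation (nucleophilic acyl substitution) of the sodium sulfonamide, in which the acyl bromide carbon reacts far faster than the CH2Br carbon; no stereocentre is made or touched.

Step 2
Reactants: 3 N-(bromoacetyl)-(2S)-bornane-10,2-sultam; 4 3,4-dihydroxybenzaldehyde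
Product: 7 N-[(E)-3-(3,4-dihydroxyphenyl)prop-2-enoyl]-(2S)-bornane-10,2-sultam, via phosphonium bromide 5 (not isolated), via phosphorus ylide 6 (not isolated)
Conditions: PPh3 (1.05 equiv), THF, rt, 3 h; then 4 (1.0 equiv), Et3N (1.2 equiv), THF, 60 °C, Ar
Reagents that add atoms: none
Why: One-pot Wittig olefination in which the imide-stabilised ylide gives the E-alkene under the usual stabilised-ylide control and tolerates the free catechol; no stereocentre is formed.

Step 3
Reactants: 8 (1S)-(−)-2,10-camphorsultam; 2 bromoacetyl bromide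
Product: 9 N-(bromoacetyl)-(2R)-bornane-10,2-sultam
Conditions: NaH (1.1 equiv), PhMe, 0 °C, 30 min; then 2 (1.2 equiv), 0 °C → rt
Reagents that add atoms: bromoacetyl bromide (2), BrCC(Br)=O
Why: Same N-acylation as step 1 in the enantiomeric series; no stereocentre is made or touched.

Step 4
Reactants: 9 N-(bromoacetyl)-(2R)-bornane-10,2-sultam; 4 3,4-dihydroxybenzaldehyde
Product: 12 N-[(E)-3-(3,4-dihydroxyphenyl)prop-2-enoyl]-(2R)-bornane-10,2-sultam, via phosphonium bromide 10 (not isolated), via phosphorus ylide 11 (not isolated)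
Conditions: PPh3 (1.05 equiv), THF, rt, 3 h; then 4 (1.0 equiv), Et3N (1.2 equiv), THF, 60 °C, Ar
Reagents that add atoms: none
Why: Same one-pot Wittig olefination as step 2, giving the E-enoyl sultam of the enantiomeric auxiliary; no stereocentre is formed.

Step 5
Reactants: 7 N-[(E)-3-(3,4-dihydroxyphenyl)prop-2-enoyl]-(2S)-bornane-10,2-sultam (2 molecules per product); 12 N-[(E)-3-(3,4-dihydroxyphenyl)prop-2-enoyl]-(2R)-bornane-10,2-sultam
Product: 16 tris-sultam trimer with both benzodioxane rings trans (ring 1: C7 R and C8 formally S; ring 2: C7 S and C8 formally R; same geometry as the target), via dimer-stage quinone methide 13 (not isolated), via bis-sultam benzodioxane dimer 14 (not isolated), via trimer-stage quinone methide 15 (not isolated)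
Conditions: 7 in one portion, Ag2CO3 (1.0 equiv), PhMe/acetone 2:1, 0.2 M, rt, dark, Ar, until 7 is consumed; then Ag2CO3 (0.5 equiv) and 12 (0.3 equiv, in acetone by syringe pump over 8 h), rt; chromatography
Reagents that add atoms: none
Why: Proposed new method: Ag2CO3 oxidises each catechol by one electron to a phenoxyl radical, and the O4 radical of one molecule of 7 couples with the C8 radical of a second (8-O-4' oxidative phenol coupling), the C8 radical reacting in its s-cis, C=O/SO2-anti conformation on the face not shielded by the pseudo-axial sulfonyl oxygen of the (2S)-sultam, which sets C8; the p-quinone methide 13 is then trapped by the neighbouring 3-OH (intramolecular oxa-Michael addition) to the favoured trans-benzodioxane 14, which sets C7; slow addition of 12 keeps its radical concentration low so that it adds endwise to the more easily oxidised alkylcatechol of 14, its (2R)-sultam directing the opposite face to give 15 and, after the same ring closure, the second trans ring of 16; the closest known chemistry is the Ag2CO3- or Ag2O-mediated oxidative coupling of caffeate esters or coniferyl alcohol with catechols to racemic trans-benzodioxane neolignans, the camphorsultam-directed 8-5 oxidative dimerisation of feruloyl sultams, and the face-selective trapping of α-acyl radicals of N-acyl camphorsultams.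

Step 6
Reactants: 16 tris-sultam trimer
Product: 17 target CNP0234042.2
Conditions: iBu2AlH (DIBAL-H, 12 equiv), THF/CH2Cl2, −78 → 0 °C; aq. KNaC4H4O6 (potassium sodium tartrate) work-up
Reagents that add atoms: none
Why: Hydride reduction of the three N-acyl sulfonamides (1,2-reduction of the enoyl unit to the E-allylic alcohol, reductive cleavage of the two saturated acyl sultams to CH2OH) releases all auxiliaries, and because reduction at low temperature outruns enolisation at C8 no stereocentre is disturbed (only the C8 descriptors change, from S/R to R/S, as C9 becomes CH2OH).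

## Compound list

1 | (1R)-(+)-2,10-camphorsultam, i.e. (2S)-bornane-10,2-sultam | N1[C@H]2C[C@@H]3CC[C@@]2(CS1(=O)=O)C3(C)C | starting material
2 | bromoacetyl bromide | BrCC(Br)=O | starting material
3 | N-(bromoacetyl)-(2S)-bornane-10,2-sultam | BrCC(=O)N1[C@H]2C[C@@H]3CC[C@@]2(CS1(=O)=O)C3(C)C | intermediate
4 | 3,4-dihydroxybenzaldehyde | O=Cc1ccc(O)c(O)c1 | starting material
5 | [2-oxo-2-((2S)-bornane-10,2-sultam-N-yl)ethyl]triphenylphosphonium bromide | O=C(C[P+](c1ccccc1)(c1ccccc1)c1ccccc1)N1[C@H]2C[C@@H]3CC[C@@]2(CS1(=O)=O)C3(C)C.[Br-] | intermediate (not isolated)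
6 | N-[(triphenylphosphoranylidene)acetyl]-(2S)-bornane-10,2-sultam | O=C(C=P(c1ccccc1)(c1ccccc1)c1ccccc1)N1[C@H]2C[C@@H]3CC[C@@]2(CS1(=O)=O)C3(C)C | intermediate (not isolated)
7 | N-[(E)-3-(3,4-dihydroxyphenyl)prop-2-enoyl]-(2S)-bornane-10,2-sultam | O=C(/C=C/c1ccc(O)c(O)c1)N1[C@H]2C[C@@H]3CC[C@@]2(CS1(=O)=O)C3(C)C | intermediate
8 | (1S)-(−)-2,10-camphorsultam, i.e. (2R)-bornane-10,2-sultam | N1[C@@H]2C[C@H]3CC[C@]2(CS1(=O)=O)C3(C)C | starting material
9 | N-(bromoacetyl)-(2R)-bornane-10,2-sultam | BrCC(=O)N1[C@@H]2C[C@H]3CC[C@]2(CS1(=O)=O)C3(C)C | intermediate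
10 | [2-oxo-2-((2R)-bornane-10,2-sultam-N-yl)ethyl]triphenylphosphonium bromide | O=C(C[P+](c1ccccc1)(c1ccccc1)c1ccccc1)N1[C@@H]2C[C@H]3CC[C@]2(CS1(=O)=O)C3(C)C.[Br-] | intermediate (not isolated)
11 | N-[(triphenylphosphoranylidene)acetyl]-(2R)-bornane-10,2-sultam | O=C(C=P(c1ccccc1)(c1ccccc1)c1ccccc1)N1[C@@H]2C[C@H]3CC[C@]2(CS1(=O)=O)C3(C)C | intermediate (not isolated)
12 | N-[(E)-3-(3,4-dihydroxyphenyl)prop-2-enoyl]-(2R)-bornane-10,2-sultam | O=C(/C=C/c1ccc(O)c(O)c1)N1[C@@H]2C[C@H]3CC[C@]2(CS1(=O)=O)C3(C)C | intermediate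
13 | dimer-stage p-quinone methide: 7 with its 4-oxygen bonded to C8 (S) of unit B, where unit B is (2S)-sultam-N-yl–CO–C8H(OAr)–C7H=(3-hydroxy-4-oxocyclohexa-2,5-dien-1-ylidene); exocyclic alkene geometry not defined | O=C(/C=C/c1ccc(O[C@@H](C=C2C=CC(=O)C(O)=C2)C(=O)N2[C@H]3C[C@@H]4CC[C@@]3(CS2(=O)=O)C4(C)C)c(O)c1)N1[C@H]2C[C@@H]3CC[C@@]2(CS1(=O)=O)C3(C)C | intermediate (not isolated)
14 | trans-benzodioxane dimer: (2S,3R)-3-(3,4-dihydroxyphenyl)-2,3-dihydro-1,4-benzodioxine with the (2S)-sultam carbonyl at C2 and the (E)-3-oxo-3-[(2S)-sultam-N-yl]prop-1-enyl chain at C6 | O=C(/C=C/c1ccc2c(c1)O[C@H](c1ccc(O)c(O)c1)[C@@H](C(=O)N1[C@H]3C[C@@H]4CC[C@@]3(CS1(=O)=O)C4(C)C)O2)N1[C@H]2C[C@@H]3CC[C@@]2(CS1(=O)=O)C3(C)C | intermediate (not isolated)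
15 | trimer-stage p-quinone methide: 14 with the 4-oxygen of its catechol bonded to C8 (R) of unit C, where unit C is (2R)-sultam-N-yl–CO–C8H(OAr)–C7H=(3-hydroxy-4-oxocyclohexa-2,5-dien-1-ylidene); exocyclic alkene geometry not defined | O=C(/C=C/c1ccc2c(c1)O[C@H](c1ccc(O[C@H](C=C3C=CC(=O)C(O)=C3)C(=O)N3[C@@H]4C[C@H]5CC[C@]4(CS3(=O)=O)C5(C)C)c(O)c1)[C@@H](C(=O)N1[C@H]3C[C@@H]4CC[C@@]3(CS1(=O)=O)C4(C)C)O2)N1[C@H]2C[C@@H]3CC[C@@]2(CS1(=O)=O)C3(C)C | intermediate (not isolated)
16 | tris-sultam trimer: 14 in which the 3,4-dihydroxyphenyl group has become a (2R,3S)-3-(3,4-dihydroxyphenyl)-2-[(2R)-sultam-N-ylcarbonyl]-2,3-dihydro-1,4-benzodioxin-6-yl group | O=C(/C=C/c1ccc2c(c1)O[C@H](c1ccc3c(c1)O[C@@H](c1ccc(O)c(O)c1)[C@H](C(=O)N1[C@@H]4C[C@H]5CC[C@]4(CS1(=O)=O)C5(C)C)O3)[C@@H](C(=O)N1[C@H]3C[C@@H]4CC[C@@]3(CS1(=O)=O)C4(C)C)O2)N1[C@H]2C[C@@H]3CC[C@@]2(CS1(=O)=O)C3(C)C | intermediate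
17 | CNP0234042.2: (E)-3-[(2R,3R)-3-{(2S,3S)-3-(3,4-dihydroxyphenyl)-2-(hydroxymethyl)-2,3-dihydro-1,4-benzodioxin-6-yl}-2-(hydroxymethyl)-2,3-dihydro-1,4-benzodioxin-6-yl]prop-2-en-1-ol | OC/C=C/c1ccc2c(c1)O[C@H](c1ccc3c(c1)O[C@@H](c1ccc(O)c(O)c1)[C@H](CO)O3)[C@@H](CO)O2 | target

## Step count and risks

Total steps: 6. Longest linear sequence: 4 (steps 1, 2, 5, 6).

**Most likely to fail, in order:**

**Step 5.** The risks are:
- the face selectivity of the sultam-directed C8–O coupling is untested (about 9:1 per coupling is hoped for by analogy);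
- the 8-O-4' versus 8-O-3' regiochemistry;
- over-oligomerisation of 7 before 12 is added;
- homocoupling of 12.

All stereo- and regioisomeric by-products carry the auxiliaries and are therefore diastereomers of 16, so chromatography at this stage is what secures the single enantiomer. A realistic yield is 15–25%.

Fallback: set out from 4 and 7. Couple 7 with a threefold excess of 4 (Ag2CO3, PhMe/acetone). Aldehyde 4 cannot act as a C8-radical donor, and its more acidic 4-OH directs the 8-O-4' mode. This gives (2S,3R)-3-(3,4-dihydroxyphenyl)-2-[(2S)-sultam-N-ylcarbonyl]-2,3-dihydro-1,4-benzodioxine-6-carbaldehyde F1. The only homocoupling by-product of 7 is 14 itself. A Wittig reaction of F1 with ylide 6 (made from 3 as in step 2) installs the unit A side chain and comes back to the route at 14, now isolated and purified. Compound 14 is then taken to 16 by the second half of step 5 run as a separate operation (slow addition of 12, Ag2CO3).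

**Step 6.** The risks are:
- the aluminium catecholate of unit C is para to the benzylic C7–O bond and could open ring 2 through a quinone methide;
- incomplete cleavage of the hindered imides;
- conjugate reduction of the enoyl unit.

Fallback: set out from 16. Silylate the catechol (TBSCl, imidazole, DMF) to the bis-silyl ether of the tris-sultam trimer F2. Reduce with DIBAL-H as in step 6 to the bis-silyl ether of the target F3. Remove the silyl groups with Et3N·3HF in THF and come back to the route at 17.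

**Step 2.** The risks are a sluggish Wittig reaction on the phenolate-deactivated aldehyde and air oxidation of the catechol under base.

Fallback: set out from 1 and commercial caffeic acid, building the enoyl sultam by acylation instead of olefination. Acetylation (Ac2O, pyridine) gives (E)-3-(3,4-diacetoxyphenyl)prop-2-enoic acid F4. Oxalyl chloride with catalytic DMF gives (E)-3-(3,4-diacetoxyphenyl)prop-2-enoyl chloride F5. The sodium salt of 1 (NaH, PhMe) is acylated by F5 to N-[(E)-3-(3,4-diacetoxyphenyl)prop-2-enoyl]-(2S)-bornane-10,2-sultam F6. Mild hydrolysis of the aryl acetates (NH4OAc, aqueous MeOH, rt) comes back to the route at 7.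

## Further compounds

F1 | step 5 | (2S,3R)-3-(3,4-dihydroxyphenyl)-2-[((2S)-bornane-10,2-sultam-N-yl)carbonyl]-2,3-dihydro-1,4-benzodioxine-6-carbaldehyde | O=Cc1ccc2c(c1)O[C@H](c1ccc(O)c(O)c1)[C@@H](C(=O)N1[C@H]3C[C@@H]4CC[C@@]3(CS1(=O)=O)C4(C)C)O2
F2 | step 6 | 16 with both phenolic OH groups of unit C as tert-butyldimethylsilyl ethers | O=C(/C=C/c1ccc2c(c1)O[C@H](c1ccc3c(c1)O[C@@H](c1ccc(O[Si](C)(C)C(C)(C)C)c(O[Si](C)(C)C(C)(C)C)c1)[C@H](C(=O)N1[C@@H]4C[C@H]5CC[C@]4(CS1(=O)=O)C5(C)C)O3)[C@@H](C(=O)N1[C@H]3C[C@@H]4CC[C@@]3(CS1(=O)=O)C4(C)C)O2)N1[C@H]2C[C@@H]3CC[C@@]2(CS1(=O)=O)C3(C)C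
F3 | step 6 | 17 with both phenolic OH groups of unit C as tert-butyldimethylsilyl ethers | OC/C=C/c1ccc2c(c1)O[C@H](c1ccc3c(c1)O[C@@H](c1ccc(O[Si](C)(C)C(C)(C)C)c(O[Si](C)(C)C(C)(C)C)c1)[C@H](CO)O3)[C@@H](CO)O2
F4 | step 2 | (E)-3-(3,4-diacetoxyphenyl)prop-2-enoic acid | CC(=O)Oc1ccc(/C=C/C(=O)O)cc1OC(C)=O
F5 | step 2 | (E)-3-(3,4-diacetoxyphenyl)prop-2-enoyl chloride | CC(=O)Oc1ccc(/C=C/C(Cl)=O)cc1OC(C)=O
F6 | step 2 | N-[(E)-3-(3,4-diacetoxyphenyl)prop-2-enoyl]-(2S)-bornane-10,2-sultam | CC(=O)Oc1ccc(/C=C/C(=O)N2[C@H]3C[C@@H]4CC[C@@]3(CS2(=O)=O)C4(C)C)cc1OC(C)=O
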